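The route rests on disconnecting the pyran ring at the aryl ether bond O1–C8a. Ring A bears its hydroxyl at C7, para to C4a and meta to C8a, so it is a disguised p-quinol: in the 4-alkyl-4-hydroxycyclohexa-2,5-dienone, C8a is an enone β-carbon. The precursor is that dienone, obtained by singlet-oxygen dearomatisation of a simple 4-alkylphenol and carrying the (S)-configured benzylic carbinol on a three-carbon tether. Mild acid then closes the ring by oxa-Michael addition and restores ring A by loss of water, a metal- and halogen-free meta C–H etherification. The same 7-OH later relays oxidation to C4, where the acylphloroglucinol adds trans to the C2 aryl group.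

Key step: step 4

Remark: flavan numbering (O1, C2–C4, C4a, C5–C8, C8a) is used for all precursors; 9-phenylnonanoic acid is taken as purchasable; 11 is carried as its C4-epimer mixture because C4 is re-ionised in step 7.

Step 1
Reactants: 1 4-hydroxybenzaldehyde; 2 1-[4-(benzyloxy)phenyl]ethan-1-one
Product: 3 (E)-1-[4-(benzyloxy)phenyl]-3-(4-hydroxyphenyl)prop-2-en-1-one
Conditions: dry HCl (cat.), EtOH, 0 °C to rt
Reagents that add atoms: none
Why: Acid-catalysed Claisen–Schmidt aldol condensation, in which the enol of 2 adds to protonated 1 and the aldol dehydrates to the conjugated (E)-enone; under acid the free phenol is tolerated, whereas a phenoxide would deactivate the aldehyde.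

Step 2
Reactants: 3 (E)-1-[4-(benzyloxy)phenyl]-3-(4-hydroxyphenyl)prop-2-en-1-one
Product: 5 (S)-1-[4-(benzyloxy)phenyl]-3-(4-hydroxyphenyl)propan-1-ol, via saturated ketone 4 (not isolated)
Conditions: RuCl[(S,S)-TsDPEN](p-cymene) (2 mol %), HCO2H/Et3N (5:2), DMF, 40 °C
Reagents that add atoms: none
Why: Tandem Noyori–Ikariya asymmetric transfer hydrogenation, in which the ruthenium hydride first reduces the polarised C=C to ketone 4 and then delivers hydride to the aryl ketone through the six-membered outer-sphere transition state, the (S,S)-ligand placing the aryl group against the cymene ring so that the (S)-carbinol (the future C2) should form with high enantioselectivity.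

Step 3
Reactants: 5 (S)-1-[4-(benzyloxy)phenyl]-3-(4-hydroxyphenyl)propan-1-ol
Product: 7 4-[(3S)-3-[4-(benzyloxy)phenyl]-3-hydroxypropyl]-4-hydroxycyclohexa-2,5-dien-1-one, via hydroperoxide 6 (not isolated)
Conditions: Oxone (2KHSO5·KHSO4·K2SO4), NaHCO3, MeCN/H2O, rt; then Me2S
Reagents that add atoms: potassium peroxymonosulfate (KHSO5, the active salt of Oxone and source of the singlet oxygen), [K+].[O-]S(=O)(=O)OO
Why: Oxidative dearomatisation of a para-alkylphenol by singlet oxygen released from buffered KHSO5 gives the para-hydroperoxy dienone 6, which Me2S reduces to p-quinol 7; no cation is formed at C4a, so the side-chain hydroxyl cannot spirocyclise as it would under hypervalent-iodine oxidation, and the remote (S)-carbinol is untouched.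

Step 4
Reactants: 7 4-[(3S)-3-[4-(benzyloxy)phenyl]-3-hydroxypropyl]-4-hydroxycyclohexa-2,5-dien-1-one
Product: 9 (S)-2-[4-(benzyloxy)phenyl]chroman-7-ol, via bicyclic hydroxy-enone 8 (not isolated)
Conditions: (±)-camphor-10-sulfonic acid (10 mol %), CH2Cl2, rt to 40 °C
Reagents that add atoms: none
Why: Protonation of the cross-conjugated dienone lets the C2 hydroxyl add to C8a, the β-carbon of either enone arm, to give the cis-fused hydroxy-enone 8; acid-catalysed enolisation towards C8 then makes the tertiary 4a-OH allylic to a conjugated dienol, so that it leaves as water to give an arenium ion that sheds H8a, which restores aromatic ring A with its hydroxyl at C7. The closest known reaction type is conjugate addition to p-quinols followed by dehydrative rearomatisation (net meta-functionalisation of a para-alkylphenol), combined with the intramolecular oxa-Michael cyclisation of hydroxyalkyl p-quinols. The pyran ring closes in the 6-exo-trig mode. No new stereocentre survives: the two ring-fusion centres of 8 are erased on aromatisation, so both diastereotopic enone arms converge on 9, and C2 keeps its (S) configuration because its C–O bond is never broken. The step needs O–C bonding meta to the ring-A oxygen and an intact p-alkoxybenzylic carbinol: the first is secured because C8a and C5 are the only electrophilic carbons within reach of the three-carbon tether, the second by a weak sulfonic acid at mild temperature, so that conjugate addition should outrun ionisation at C2.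

Step 5
Reactants: 9 (S)-2-[4-(benzyloxy)phenyl]chroman-7-ol
Product: 11 (2S,4RS)-2-[4-(benzyloxy)phenyl]-4-methoxychroman-7-ol, via quinone methide 10 (not isolated)
Conditions: DDQ (1.05 equiv), CH2Cl2/MeOH (4:1), 0 °C
Reagents that add atoms: methanol, CO
Why: DDQ dehydrogenation of a para-alkylphenol, in which the free 7-OH directs hydride loss to C4 (para-benzylic and ortho to O1) to give quinone methide 10, which methanol traps by 1,6-addition; C2–H and the benzyl ether have no para-hydroxyl partner and should be left alone, and the C4 configuration is irrelevant because C4 is re-ionised in step 7.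

Step 6
Reactants: 12 phloroglucinol; 13 9-phenylnonanoic acid
Product: 14 9-phenyl-1-(2,4,6-trihydroxyphenyl)nonan-1-one
Conditions: BF3·OEt2 (as solvent), 85 °C; aqueous NaOAc work-up
Reagents that add atoms: none
Why: Friedel–Crafts C-acylation of phloroglucinol with the free acid in BF3·OEt2, as used for polyhydroxyaryl ketones; the first acyl group deactivates the ring against a second acylation and the remote phenyl ring is far less nucleophilic.

Step 7
Reactants: 11 (2S,4RS)-2-[4-(benzyloxy)phenyl]-4-methoxychroman-7-ol; 14 9-phenyl-1-(2,4,6-trihydroxyphenyl)nonan-1-one (3 equiv)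
Product: 16 1-{3-[(2S,4R)-2-[4-(benzyloxy)phenyl]-7-hydroxychroman-4-yl]-2,4,6-trihydroxyphenyl}-9-phenylnonan-1-one, via flavan-4-yl cation 15 (not isolated)
Conditions: (±)-camphor-10-sulfonic acid (10 mol %), THF/CH2Cl2 (1:4), −20 °C to rt
Reagents that add atoms: none
Why: Acid-catalysed Friedel–Crafts alkylation of the kind used for 4-arylflavans, in which 11 is protonated on its methoxy oxygen and loses methanol to the flavan-4-yl cation 15 (a benzylic cation stabilised by the para 7-OH and the ortho ring oxygen O1), and a free ring carbon of 14 attacks C4 pseudo-axially on the half-chair face opposite the equatorial C2 aryl group, which should set C4 as (R), trans to C2; the two free positions of 14 are equivalent and its excess should outcompete ring A of a second flavan.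

Step 8
Reactants: 16 1-{3-[(2S,4R)-2-[4-(benzyloxy)phenyl]-7-hydroxychroman-4-yl]-2,4,6-trihydroxyphenyl}-9-phenylnonan-1-one
Product: 17 (+)-myristinin D
Conditions: H2 (1 atm), Pd/C (10 %), EtOAc/MeOH, rt
Reagents that add atoms: none
Why: Hydrogenolysis of the benzyl aryl ether over Pd/C; the flavan C2–O bond, the diarylmethine C4 and the hydrogen-bonded aryl ketone should not be cleaved under one atmosphere of hydrogen at room temperature, so both stereocentres are kept.

Compound list

1 | 4-hydroxybenzaldehyde | O=Cc1ccc(O)cc1 | starting material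
2 | 1-[4-(benzyloxy)phenyl]ethan-1-one | CC(=O)c1ccc(OCc2ccccc2)cc1 | starting material
3 | (E)-1-[4-(benzyloxy)phenyl]-3-(4-hydroxyphenyl)prop-2-en-1-one | O=C(/C=C/c1ccc(O)cc1)c1ccc(OCc2ccccc2)cc1 | intermediate
4 | 1-[4-(benzyloxy)phenyl]-3-(4-hydroxyphenyl)propan-1-one (saturated ketone) | O=C(CCc1ccc(O)cc1)c1ccc(OCc2ccccc2)cc1 | intermediate (not isolated)
5 | (S)-1-[4-(benzyloxy)phenyl]-3-(4-hydroxyphenyl)propan-1-ol | O[C@@H](CCc1ccc(O)cc1)c1ccc(OCc2ccccc2)cc1 | intermediate
6 | 4-[(3S)-3-[4-(benzyloxy)phenyl]-3-hydroxypropyl]-4-hydroperoxycyclohexa-2,5-dien-1-one | O=C1C=CC(OO)(CC[C@H](O)c2ccc(OCc3ccccc3)cc2)C=C1 | intermediate (not isolated)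
7 | 4-[(3S)-3-[4-(benzyloxy)phenyl]-3-hydroxypropyl]-4-hydroxycyclohexa-2,5-dien-1-one (p-quinol) | O=C1C=CC(O)(CC[C@H](O)c2ccc(OCc3ccccc3)cc2)C=C1 | intermediate
8 | (2S)-2-[4-(benzyloxy)phenyl]-4a-hydroxy-2,3,4,4a,8,8a-hexahydro-7H-chromen-7-one, cis-fused (one of the two convergent ring-fusion diastereomers is drawn) | O=C1C=C[C@]2(O)CC[C@@H](c3ccc(OCc4ccccc4)cc3)O[C@@H]2C1 | intermediate (not isolated)
9 | (S)-2-[4-(benzyloxy)phenyl]chroman-7-ol | Oc1ccc2CC[C@@H](c3ccc(OCc4ccccc4)cc3)Oc2c1 | intermediate
10 | (S)-2-[4-(benzyloxy)phenyl]-2,3-dihydro-7H-chromen-7-one (quinone methide) | O=C1C=CC2=CC[C@@H](c3ccc(OCc4ccccc4)cc3)OC2=C1 | intermediate (not isolated)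
11 | (2S,4RS)-2-[4-(benzyloxy)phenyl]-4-methoxychroman-7-ol (both C4 epimers) | COC1C[C@@H](c2ccc(OCc3ccccc3)cc2)Oc2cc(O)ccc21 | intermediate
12 | phloroglucinol (benzene-1,3,5-triol) | Oc1cc(O)cc(O)c1 | starting material
13 | 9-phenylnonanoic acid | OC(=O)CCCCCCCCc1ccccc1 | starting material
14 | 9-phenyl-1-(2,4,6-trihydroxyphenyl)nonan-1-one | O=C(CCCCCCCCc1ccccc1)c1c(O)cc(O)cc1O | intermediate
15 | (2S)-2-[4-(benzyloxy)phenyl]-7-hydroxychroman-4-ylium (flavan-4-yl cation, formed from 11 by acid-promoted loss of methanol; camphorsulfonate is the counter-ion) | Oc1ccc2[CH+]C[C@@H](c3ccc(OCc4ccccc4)cc3)Oc2c1 | intermediate (not isolated)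
16 | 1-{3-[(2S,4R)-2-[4-(benzyloxy)phenyl]-7-hydroxychroman-4-yl]-2,4,6-trihydroxyphenyl}-9-phenylnonan-1-one (4'-O-benzyl myristinin D) | O=C(CCCCCCCCc1ccccc1)c1c(O)cc(O)c([C@@H]2C[C@@H](c3ccc(OCc4ccccc4)cc3)Oc3cc(O)ccc32)c1O | intermediate
17 | (+)-myristinin D, 1-{2,4,6-trihydroxy-3-[(2S,4R)-7-hydroxy-2-(4-hydroxyphenyl)chroman-4-yl]phenyl}-9-phenylnonan-1-one | O=C(CCCCCCCCc1ccccc1)c1c(O)cc(O)c([C@@H]2C[C@@H](c3ccc(O)cc3)Oc3cc(O)ccc32)c1O | target

Total step count: 8. Longest linear sequence: 7 steps (steps 1, 2, 3, 4, 5, 7, 8); step 6 is a one-step branch.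

Steps most likely to fail

Step 4 (key step). The acid may ionise the p-alkoxybenzylic C2–O bond, which would cost configuration at C2 and let the quinol hydroxyl capture the cation as a spiro-ether. It may also trigger a dienone–phenol shift faster than the oxa-Michael addition and dehydration. The fallback forms the same O1–C8a bond by copper-catalysed intramolecular Ullmann etherification. It sets out from 2 and comes back at 9. Purchased 2-bromo-4-hydroxybenzaldehyde F1 is protected with MOMCl and EtN(i-Pr)2 as 2-bromo-4-(methoxymethoxy)benzaldehyde F2. Condensation with 2 (KOH, EtOH) should give the bromo-chalcone F3. The tandem transfer hydrogenation of step 2 should give the (S)-bromo alcohol F4. CuI, 1,10-phenanthroline and Cs2CO3 in toluene at 110 °C should close the ring to the MOM-protected flavan F5, with retention at C2 because only the O–H bond reacts. HCl in MeOH at rt then frees the phenol to give 9.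

Step 5. Over-oxidation may occur: loss of H3 from the ionised intermediate would give the flav-3-ene, which DDQ can dehydrogenate further to the flavylium ion and so destroy C2, or a second hydride abstraction may convert 11 into the chroman-4-one. The fallback sets out from 9 and comes back at 16, bypassing 11. Phenol 9 is oxidised with Ag2O in CH2Cl2 at −20 °C; this surface oxidant acts only on the phenolic O–H and cannot abstract hydride. The resulting quinone methide 10 is filtered cold from the silver directly into a solution of 14 with catalytic pyridinium p-toluenesulfonate. 1,6-Addition should then give 16 with the same facial preference as in step 7. No new compound arises.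

Step 7. The flavan-4-yl cation may alkylate ring A of a second flavan (oligomerisation), and reversible ionisation under acid may erode the kinetic trans preference. The fallback sets out from 11 and comes back at 16. Acetylation (Ac2O, pyridine) gives (2S,4RS)-2-[4-(benzyloxy)phenyl]-4-methoxychroman-7-yl acetate F6. Its ring A is deactivated as a nucleophile and can no longer form a quinone methide. BF3·OEt2 in CH2Cl2/THF at −40 °C binds the methoxy group, and the discrete cation should be captured by 14 under kinetic control to give (2S,4R)-2-[4-(benzyloxy)phenyl]-4-[2,4,6-trihydroxy-3-(9-phenylnonanoyl)phenyl]chroman-7-yl acetate F7 (the 7-O-acetate of 16). K2CO3 in MeOH at rt removes the acetate and returns 16.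

Further compounds

F1 | step 4 | 2-bromo-4-hydroxybenzaldehyde (purchased) | O=Cc1ccc(O)cc1Br
F2 | step 4 | 2-bromo-4-(methoxymethoxy)benzaldehyde | COCOc1ccc(C=O)c(Br)c1
F3 | step 4 | (E)-1-[4-(benzyloxy)phenyl]-3-[2-bromo-4-(methoxymethoxy)phenyl]prop-2-en-1-one | O=C(/C=C/c1ccc(OCOC)cc1Br)c1ccc(OCc2ccccc2)cc1
F4 | step 4 | (S)-1-[4-(benzyloxy)phenyl]-3-[2-bromo-4-(methoxymethoxy)phenyl]propan-1-ol | O[C@@H](CCc1ccc(OCOC)cc1Br)c1ccc(OCc2ccccc2)cc1
F5 | step 4 | (S)-2-[4-(benzyloxy)phenyl]-7-(methoxymethoxy)chroman | COCOc1ccc2CC[C@@H](c3ccc(OCc4ccccc4)cc3)Oc2c1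
F0 | step 5 | none | none
F6 | step 7 | (2S,4RS)-2-[4-(benzyloxy)phenyl]-4-methoxychroman-7-yl acetate | COC1C[C@@H](c2ccc(OCc3ccccc3)cc2)Oc2cc(OC(C)=O)ccc21
F7 | step 7 | (2S,4R)-2-[4-(benzyloxy)phenyl]-4-[2,4,6-trihydroxy-3-(9-phenylnonanoyl)phenyl]chroman-7-yl acetate | O=C(CCCCCCCCc1ccccc1)c1c(O)cc(O)c([C@@H]2C[C@@H](c3ccc(OCc4ccccc4)cc3)Oc3cc(OC(C)=O)ccc32)c1O
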